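The data are simulated with made-up constants; scatter was added.

Early readings opened the meeting on the new flasks, where starting material meets partner to give target, with protic impurity present, and where the amount of target at 2.0 h is wanted.

| flask | starting material | partner | protic impurity | remark | time |
|---|---|---|---|---|---|
| red | 0.13 M | 0.117 M | 0.83 mM | run made earlier |  |
| violet | 0.13 M | 0.117 M | 1.3 mM | run made earlier |  |
| green | 0.13 M | 0.117 M | 2 mM | run made earlier |  |
| teal | 0.13 M | 0.22 M | 2.6 mM | run made earlier |  |
| birch | 0.080 M | 0.117 M | 1.20 mM |  | 2.0 h |
| alder | 0.13 M | 0.200 M | 0.800 mM |  | 2.0 h |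
| maple | 0.060 M | 0.500 M | 2.60 mM |  | 2.0 h |
| elm | 0.13 M | 0.117 M | 2.60 mM |  | 2.0 h |

| run | time / min | target / % | starting material / % |
|---|---|---|---|
| red | 10.0 | 36.6 | 22.5 |
| red | 30.0 | 45.5 | 2.2 |
| red | 60.0 | 47.2 | 0 |
| red | 80.0 | 47.0 | 0.1 |
| red | 120 | 47.3 | 2.1 |
| violet | 25.0 | 45.6 | 4.5 |
| violet | 50.0 | 47.0 | 0 |
| violet | 80.0 | 46.4 | 0 |
| violet | 90.0 | 47.6 | 0 |
| violet | 120 | 46.9 | 0 |
| green | 25.0 | 44.9 | 4.9 |
| green | 50.0 | 46.7 | 0.5 |
| green | 80.0 | 46.7 | 0.5 |
| green | 90.0 | 46.6 | 0 |
| green | 120 | 46.8 | 0 |
| teal | 10.0 | 56.8 | 12.5 |
| teal | 30.0 | 63.9 | 0.3 |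
| teal | 60.0 | 64.1 | 0.1 |
| teal | 80.0 | 64.8 | 0 |
| teal | 120 | 64.7 | 0 |

(readings scatter by 0.5 percentage points)



1. ranking by amount of target, in percent of the starting material charged, from high to low, at 2.0 h (birch / alder / maple / elm)
2. the amount of target, in percent of the starting material charged of the flask you put first, at 2.0 h
3. the amount of target, in percent of the starting material charged of the flask you put last, at 2.0 h

The kineticist took the red run at 10.0 min. Starting material stood at 22.5%, which, read as a first-order fall, means a half-life near 4.65 min, far shorter than 2.0 h, so she argued that plateaus are what is asked. She added that target was already 47.2% of the starting material consumed in the red run, matching its last reading of 47.3%.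

The process chemist set protic impurity aside for these estimates: from red to green its charge rose from 0.83 mM to 2 mM, yet the last reading of target moved 0.5 percentage points, against a scatter of 0.5 points. Teal, with 0.22 M of partner and 2.6 mM of protic impurity, read 64.7%.

The chair therefore proposed a share: target is m/(m + level), with m the mean c(partner), taken as the charge less half of the target formed. Red gives a level of 0.0961 M and teal 0.0971 M. Their mean is the break-even partner level, the c(partner) at which target and the losses together take starting material equally fast, 0.0966 M; c(partner) over it is the selectivity factor.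

A sceptic objected that each earlier run charged 0.13 M of starting material, so birch and maple lie outside what was read. The chair reckoned with the mean level all the same: maple 83.1%, alder 62.3%, birch 50.1%, elm 47.2%.

The forecast gives maple > alder > birch > elm, with 83% first and 46.5% last, lower than the 47.2% reckoned here for elm, holding that “Selectivity is therefore set by competition”.

The flasks give maple > alder > birch > elm: maple 85.5%, alder 62.5%, birch 53.5%, elm 46.8%.

    2 starting material → side product B (k = 14.0 M⁻¹ h⁻¹)
    starting material + protic impurity → quenched substrate (k = 98.0 M⁻¹ h⁻¹)
    starting material → side product A (k = 2.90 h⁻¹)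
    starting material + partner → target (k = 49.0 M⁻¹ h⁻¹)

In maple the step to target starts 8.4 times as fast as the step to side product A, and the flask ends with 85.5% target against 10.7% side product A; that amount of target puts the break-even level read back from maple at 0.0806 M, below the 0.0966 M read at 0.13 M of starting material. Carried to a flask like maple but charged with 0.85 M of partner, that level gives 91.1% target, and that flask holds 91.0%.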